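Decide first what to watch: not the conversion, but the amount of complex with three exchanged over the amount of complex with two exchanged at one moment.

| setting | north-west | north-east | Saturday's | Thursday's | Sunday's |
|---|---|---|---|---|---|
| starting complex | 0.25 M | 0.25 M | 0.25 M | 0.25 M | 0.25 M |
| incoming ligand | 1.4 equiv | 2.8 equiv | 2.00 equiv | 2.50 equiv | 4.00 equiv |
| leaving ligand | 5 equiv | 5 equiv | 5.00 equiv | 5.00 equiv | 5.00 equiv |
| remark | run made earlier | run made earlier |  |  |  |
| time |  |  | 5.0 h | 5.0 h | 5.0 h |

- north-west (time / h: complex with two exchanged / %, complex with three exchanged / %): 0.250: 0.8, 0; 0.500: 1.2, 0; 0.833: 3.8, 0.1; 1.33: 7.3, 0.1; 2.00: 10.9, 0; 4.00: 23.4, 1.1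
- north-east (time / h: complex with two exchanged / %, complex with three exchanged / %): 0.250: 1.4, 0; 0.500: 4.9, 0; 0.833: 11.3, 0.4; 1.33: 19.2, 0; 2.00: 28.8, 0.7; 4.00: 49.6, 3.6

(each reading ± 0.5 percentage points)

* complex with two exchanged at the end, in percent of the starting complex charged, for each flask in turn (Saturday's, Thursday's, Sunday's)

- the numbers in the tables scatter by 0.5 percentage points (one standard deviation)
- a reading or a percentage of complex with three exchanged counts all its forms, free or not

Climb the time scales rung by rung. In the north-east run, the first rung is a short lag: complex with two exchanged reads 1.4% after 0.250 h. The second rung takes hours: the same complex climbs roughly in a straight line, to 19.2% after 1.33 h and 49.6% after 4.00 h. The next rung is complex with three exchanged, which reads 3.6% after 4.00 h, far less than the 49.6% of complex with two exchanged. That reading carries a scatter of 0.5 percentage points.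

Their quotient, as read in the north-east run, is 0.0726, and this number is the spill ratio, [complex with three exchanged] with all its forms counted over [complex with two exchanged], a running selectivity. Now suppose each complex with three exchanged forms from one with two exchanged and one incoming ligand. While the second climbs linearly and the incoming ligand stays in proportion to its charge, the ratio should then grow with the equivalents of incoming ligand times the time, at the same charge of starting complex and leaving ligand. Scaling this reading to 5.0 h gives an estimate that stretches both assumptions and carries the scatter: I reckon 0.0648 for Saturday's flask and 0.130 for Sunday's, which is twice as much.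

These ratios speak of the spill from complex with two exchanged, not of its yield. The forecast, reasoning that “doubling the incoming ligand raises the rate”, gave 39%, 48% and 64% for Saturday's, Thursday's and Sunday's flasks.

The flasks give 42.0%, 51.4% and 66.7%, so the forecast held.

    complex with two exchanged + incoming ligand → leaving ligand + complex with three exchanged (k = 2.70 × 10⁻⁵ /M/s)
    incoming ligand ⇌ dormant form (K = 0.360, k = 1.90 × 10⁻⁴ /s)
    complex with three exchanged + incoming ligand → leaving ligand + complex with four exchanged (k = 2.50 × 10⁻⁴ /M/s)
    starting complex + incoming ligand → leaving ligand + complex with one exchanged (k = 2.00 × 10⁻⁴ /M/s)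
    starting complex + complex with three exchanged ⇌ idle adduct, settled at all times (K = 88.0 /M)
    complex with one exchanged + incoming ligand → leaving ligand + complex with two exchanged (k = 6.40 × 10⁻⁴ /M/s)

In Saturday's flask at 5.00 h, complex with two exchanged is made 8.72 times faster than it is used up, each step taken net. With the complex with three exchanged held in idle adduct counted, Saturday's spill ratio at that time comes to 0.0543 against the reckoned 0.0648, and Sunday's at the same time comes to 0.132 against the reckoned 0.130.

The data were generated by integration for an exercise, and the scatter is random.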